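**Assumption:** Coloratanin A as drawn has no stereocentres and no E/Z-defined alkene (the prenyl terminus carries two methyls), so it is achiral and there is no enantiomer to select.

**Retrosynthetic overview**
1. Target ⇒ 7,4'-bis-MOM ether 9 (global MOM removal last).
2. C6 prenyl ⇒ C6–I + prenylBpin (α-selective Suzuki); C6–I ⇒ iodination ortho to the free, chelated 5-OH.
3. 3'-(3-Hydroxy-3-methylbutyl) ⇒ 3'-Br + 9-BBN adduct of 2-methyl-3-buten-2-ol (B-alkyl Suzuki), done before any iodine or prenyl is present.
4. 3'-Bromogenistein core ⇒ phloroglucinol + 3-bromo-4-hydroxyphenylacetic acid + one carbon from DMF.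
5. Ring order: A and B rings are purchased; only the pyranone C-ring is formed (step 1).

**Step 1**
Reactants: 1 phloroglucinol (anhydrous); 2 3-bromo-4-hydroxyphenylacetic acid
Product: 3 3-(3-bromo-4-hydroxyphenyl)-5,7-dihydroxy-4H-chromen-4-one (3'-bromogenistein)
Conditions: BF3·OEt2 (neat), 85 °C, 2 h; cool, DMF; then MsCl, DMF, 70 °C, 2 h (one pot); aq NaOAc work-up
Reagents that add atoms: DMF, CN(C)C=O (supplies C-2)
Why: Friedel–Crafts acylation of symmetric phloroglucinol gives the deoxybenzoin BF2 chelate (not isolated), whose methylene is formylated by the DMF/MsCl Vilsmeier reagent and cyclises to the isoflavone (one-pot deoxybenzoin isoflavone synthesis).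

**Step 2**
Reactants: 3
Product: 4 3-[3-bromo-4-(methoxymethoxy)phenyl]-5-hydroxy-7-(methoxymethoxy)-4H-chromen-4-one
Conditions: MOMCl (2.3 equiv), K2CO3, acetone, 0 °C → rt
Reagents that add atoms: chloromethyl methyl ether, COCCl
Why: Williamson-type O-alkylation occurs at the 7- and 4'-phenols, while the 5-OH is hydrogen-bonded to the C4 carbonyl and stays free.

**Step 3**
Reactants: 4; 5 2-methyl-3-buten-2-ol
Product: 6 5-hydroxy-3-[3-(3-hydroxy-3-methylbutyl)-4-(methoxymethoxy)phenyl]-7-(methoxymethoxy)-4H-chromen-4-one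
Conditions: 5 (2 equiv), 9-BBN (0.5 M in THF, 4.2 equiv), 0 °C → rt, 6 h; then degassed 3 M aq K3PO4 (destroys residual B–H), 4, Pd(dppf)Cl2·CH2Cl2 (10 mol %), DMF, 60 °C
Reagents that add atoms: 2-methyl-3-buten-2-ol (5), C=CC(C)(C)O
Why: Anti-Markovnikov hydroboration gives the primary B-alkyl-9-BBN, which undergoes B-alkyl Suzuki–Miyaura coupling with the aryl bromide; quenching B–H first protects the chromone carbonyl from reduction.

**Step 4**
Reactants: 6
Product: 7 5-hydroxy-3-[3-(3-hydroxy-3-methylbutyl)-4-(methoxymethoxy)phenyl]-6-iodo-7-(methoxymethoxy)-4H-chromen-4-one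
Conditions: BnMe3N+ ICl2− (1.1 equiv), CaCO3, CH2Cl2/MeOH (5:2), rt
Reagents that add atoms: benzyltrimethylammonium dichloroiodate, C[N+](C)(C)Cc1ccccc1.Cl[I-]Cl (delivers I)
Why: Electrophilic aromatic iodination of 5-hydroxy-7-alkoxy chromones goes ortho to the free chelated 5-OH (C6, not C8); the B-ring aryl MOM ether is unreactive under these buffered conditions, and no alkene is present yet to add ICl.

**Step 5**
Reactants: 7; 8 3-methylbut-2-enylboronic acid pinacol ester (prenylBpin)
Product: 9 5-hydroxy-3-[3-(3-hydroxy-3-methylbutyl)-4-(methoxymethoxy)phenyl]-7-(methoxymethoxy)-6-(3-methylbut-2-en-1-yl)-4H-chromen-4-one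
Conditions: 8 (3 equiv), Pd(dppf)Cl2·CH2Cl2 (10 mol %), Cs2CO3, THF/H2O (10:1), degassed, 70 °C
Reagents that add atoms: prenylBpin (8), CC(C)=CCB1OC(C)(C)C(C)(C)O1
Why: Suzuki–Miyaura allylation, where reductive elimination from the equilibrating allyl-Pd occurs at the unhindered primary terminus to give the linear (α) prenyl arene at the hindered C6 position.

**Step 6**
Reactants: 9
Product: 10 Coloratanin A, 5,7-dihydroxy-3-[4-hydroxy-3-(3-hydroxy-3-methylbutyl)phenyl]-6-(3-methylbut-2-en-1-yl)-4H-chromen-4-one
Conditions: 3 M aq HCl, MeOH/THF, 45–50 °C, followed by TLC; NaHCO3 quench as soon as complete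
Reagents that add atoms: none
Why: Mild acetal hydrolysis removes both aryl MOM ethers under dilute, water-rich conditions that are too weak to ionise the non-benzylic tertiary alcohol or cyclise the prenyl group onto the neighbouring phenols.

**Compound list**
1 | phloroglucinol | Oc1cc(O)cc(O)c1 | starting material
2 | 3-bromo-4-hydroxyphenylacetic acid | OC(=O)Cc1ccc(O)c(Br)c1 | starting material
3 | 3'-bromogenistein | O=c1c(-c2ccc(O)c(Br)c2)coc2cc(O)cc(O)c12 | intermediate
4 | 7,4'-bis-O-MOM-3'-bromogenistein | COCOc1cc(O)c2c(c1)occ(-c1ccc(OCOC)c(Br)c1)c2=O | intermediate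
5 | 2-methyl-3-buten-2-ol | C=CC(C)(C)O | starting material
6 | 3'-(3-hydroxy-3-methylbutyl)-7,4'-bis-O-MOM-genistein | COCOc1cc(O)c2c(c1)occ(-c1ccc(OCOC)c(CCC(C)(C)O)c1)c2=O | intermediate
7 | 6-iodo derivative of 6 | COCOc1cc2occ(-c3ccc(OCOC)c(CCC(C)(C)O)c3)c(=O)c2c(O)c1I | intermediate
8 | prenylboronic acid pinacol ester | CC(C)=CCB1OC(C)(C)C(C)(C)O1 | starting material
9 | 6-prenyl-3'-(3-hydroxy-3-methylbutyl)-7,4'-bis-O-MOM-genistein | COCOc1cc2occ(-c3ccc(OCOC)c(CCC(C)(C)O)c3)c(=O)c2c(O)c1CC=C(C)C | intermediate
10 | Coloratanin A | CC(C)=CCc1c(O)cc2occ(-c3ccc(O)c(CCC(C)(C)O)c3)c(=O)c2c1O | target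

**Total steps:** 6. **Longest linear sequence:** 6 (fully linear from 1; compounds 2, 5 and 8 are purchased).

**Three steps most likely to fail, with fallbacks**
- **Step 5 (prenyl Suzuki).** Risks are α/γ (reverse-prenyl) mixtures and protodeiodination at the electron-rich, di-ortho-substituted iodide. Fallback: install a plain allyl group and convert it to prenyl by cross-metathesis with 2-methyl-2-butene (Grubbs II). The allyl group can come from Stille coupling of 7 with allylSnBu3, or, bypassing the iodide, from 5-O-allylation of 6 and thermal ortho-Claisen rearrangement (C6 is the only free ortho position).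
- **Step 3 (B-alkyl Suzuki).** Risks are slow coupling at the ortho-alkoxy aryl bromide and borane side reactions with the chromone. Fallback: Sonogashira coupling of 4 with 2-methyl-3-butyn-2-ol, then H2, Pd/C reduction of the aryl alkyne to the saturated chain (no prenyl is present at this stage), giving the same compound 6.
- **Step 6 (acidic MOM removal).** Risk is acid-promoted chroman formation, either from the tertiary alcohol with the 4'-OH or from the prenyl group with the 5-/7-OH. Fallback: change the protecting-group strategy at step 2 to fluoride-labile silyl ethers (7,4'-bis-TIPS, 5-OH still free) and finish with AcOH-buffered TBAF at 0 °C, so the final step involves no acid.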